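The rate constants were chosen freely, and the outcome is calculated.

Percent of the charge is the unit of this account: D, D.X, Q and G count against the D charged, X against its own charge.

    D + X ⇌ Q (K1 = 10 M⁻¹, k1 = 4.6 × 10⁻⁴ M⁻¹ s⁻¹)
    Q ⇌ G (K2 = 2.6, k2 = 2.7 × 10⁻⁴ s⁻¹)
    D + X → D.X (k3 = 0.0016 M⁻¹ s⁻¹)
    Q → D.X (k4 = 1.9 × 10⁻⁵ s⁻¹)

| flask | D | X | time | remark |
|---|---|---|---|---|
| midnight | 0.12 M | 0.600 equiv (fed, over 1.20 h) | 1.5 h | all but X at the start; X goes in evenly over 1.20 h, the run ends at 1.5 h |
| dusk | 0.12 M | 0.600 equiv | 1.5 h | everything together in a closed stirred flask, run for 1.5 h |
| noon | 0.12 M (fed, over 1.20 h) | 0.600 equiv | 1.5 h | a stirred flask in which D is dosed at a steady rate over 1.20 h without added volume, worked up at 1.5 h |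
| autumn | 0.12 M | 0.600 equiv |  | a single well-mixed tank run continuously and read at steady state, 1.5 h in it on average |

* the set-up with the highest amount of D.X at the outlet or at the end, in percent of the D put in ("none" if the first two lie within 2 percentage points) (midnight / dusk / noon / autumn / none)
* amount of D.X at the outlet or at the end, in percent of the D put in, midnight
* amount of D.X at the outlet or at the end, in percent of the D put in, dusk
* amount of D.X at the outlet or at the end, in percent of the D put in, noon
* amount of D.X at the outlet or at the end, in percent of the D put in, autumn

- the stated concentrations are those of everything mixed, before any reaction; amounts are the same in each set-up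
- the feed brings no volume worth counting
- run time (midnight): 1.5 h

I followed one D through dusk, the closed flask. In the first instants it met X and stood at a fork: straight to D.X, or into Q. Both ways run on the same product of D and X, so their ratio, a selectivity factor of 3.48, holds no concentration. The chance of the straight way came to 77.7 %. I called this the direct share, the chance that a D taken by X becomes D.X at once.

In the middle of dusk, a Q formed earlier stood at a fork of its own, with a chance of 80.6 % for G, 5.67 % for D.X and 13.7 % back to D and X. So I booked Q and G as a side pocket and dropped the ways back.

That left one reckoning: D.X is the direct share times the fraction of D lost. For the end of dusk, the second-order balance of the two ways together gave a lost fraction of 38.3 %. In this reckoning X, the limiting reagent at 0.600 equiv, kept 36.2 % of its charge. My dusk figure was 29.7 %.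

In midnight and noon the feed came evenly, so the fed reagent had on average 0.900 h in the flask, less than the 1.5 h of dusk. The same balance over that time lost 29.1 %, which gave 22.6 % for both. For autumn, the tank balance with 1.5 h of average stay lost 29.2 %, which gave 22.6 %. So I put dusk above the others, by 7.1 percentage points.

The forecast named dusk. It gave 22.3 % for midnight, 30.2 % for dusk, 22.6 % for noon and 23.3 % for autumn. Its grounds included that “about 78% of that flux goes directly to D.X”. It stood above my figures for dusk and autumn.

The simulation gave dusk as best, with 30.3 % there, against 22.1 % for midnight, 22.5 % for noon and 23.3 % for autumn. Dusk kept 62 % of its D free at 1.50 h, and the direct share of the D gone is 29.5 %. The neighbour flask was midnight with 2.40 equiv of X, and it kept 24.0 % of its D free. The direct share of the D gone there is 59.1 %, and the flask held 60.5 % of D.X.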